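Target read as (−)-epigallocatechin-(4β→8)-(+)-catechin. The upper unit has rings A/C/B, the lower unit rings D/F/E, and flavan numbering is used in each unit.
Cuts: (a) eleven O–benzyl bonds. (b) In one operation, O1–C8a of ring F and C4 (ring C)–C8 (ring D). (c) C4–C4a of the lower unit, leading back to a fluoroarene and a three-carbon epoxide that carries ring E.
Enabling feature: in ring D the ether carbon C8a and the interflavan carbon C8 are direct neighbours, and C8 is flanked by O-7. This is the addition pattern of a C8≡C8a aryne: the tethered C2 alkoxide adds to C8a and the charge appears on C8, where the upper unit must be attached.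
Forward order: rings A, B and C come intact from epigallocatechin, activated at C4. Ring D (from 1,3,5-trifluorobenzene) is joined to the ring-E epoxide at C4–C4a. Ring F closes last and releases the C8 carbanion, which forms the interflavan bond in the same flask. The helpers (F, the 4-ether, the O-3 benzyl group) leave in the key step or in the final hydrogenolysis.
Stereochemistry: upper C2/C3 come from the chiral pool. Lower C2/C3 come from one Sharpless kinetic resolution; the anti epoxy alcohol is carried into the 2,3-trans ring F because the C2–O bond is never broken. Upper C4 is set by β-face attack, anti to the 3-O and 2-aryl groups.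
Key step: step 11

Assumption: (−)-epigallocatechin, 3,4-bis(benzyloxy)benzaldehyde and 1,3,5-trifluorobenzene are taken as commercial materials.

Step 1
Reactants: 1 1,3,5-trifluorobenzene
Product: 2 1,3-bis(benzyloxy)-5-fluorobenzene
Conditions: BnOH (2.1 equiv), NaH (2.2 equiv), THF, 0 °C; then 1, DMF, 80 °C
Reagents that add atoms: benzyl alcohol OCc1ccccc1
Why: Double nucleophilic aromatic substitution (SNAr), in which each fluorine is activated by the meta halogens and every benzyloxy group introduced slows the next displacement, so two equivalents of alkoxide should stop at the monofluoride.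

Step 2
Reactants: 3 3,4-bis(benzyloxy)benzaldehyde
Product: 4 rac-1-[3,4-bis(benzyloxy)phenyl]prop-2-en-1-ol
Conditions: vinylmagnesium bromide, THF, 0 °C; aq NH4Cl
Reagents that add atoms: vinylmagnesium bromide C=C[Mg]Br
Why: Grignard 1,2-addition to an aromatic aldehyde, in which the carbinol centre is formed as the racemate and is resolved in step 3.

Step 3
Reactants: 4 rac-1-[3,4-bis(benzyloxy)phenyl]prop-2-en-1-ol
Product: 5 (R)-[3,4-bis(benzyloxy)phenyl][(S)-oxiran-2-yl]methanol (anti epoxy alcohol)
Conditions: Ti(OiPr)4 (10 mol %), D-(−)-diisopropyl tartrate (12 mol %), t-BuOOH (0.45 equiv), 4 Å MS, CH2Cl2, −20 °C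
Reagents that add atoms: tert-butyl hydroperoxide CC(C)(C)OO
Why: Sharpless kinetic resolution, in which the Ti/D-(−)-tartrate catalyst should epoxidise the (S)-alcohol much faster than the (R)-alcohol and give the erythro (anti) epoxy alcohol, fixing the later C2 (R) and C3 (S) of ring F at once, while unreacted (R)-4 is removed by chromatography.

Step 4
Reactants: 5 (R)-[3,4-bis(benzyloxy)phenyl][(S)-oxiran-2-yl]methanol
Product: 6 tert-butyl{(R)-[3,4-bis(benzyloxy)phenyl][(S)-oxiran-2-yl]methoxy}dimethylsilane
Conditions: TBSCl, imidazole, DMF, rt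
Reagents that add atoms: tert-butyldimethylsilyl chloride CC(C)(C)[Si](C)(C)Cl
Why: Standard silylation under weakly basic conditions that leaves the epoxide and both stereocentres untouched and masks the later O1 during steps 5 and 6.

Step 5
Reactants: 2 1,3-bis(benzyloxy)-5-fluorobenzene; 6 tert-butyl{(R)-[3,4-bis(benzyloxy)phenyl][(S)-oxiran-2-yl]methoxy}dimethylsilane
Product: 8 (2S,3R)-1-[2,4-bis(benzyloxy)-6-fluorophenyl]-3-[3,4-bis(benzyloxy)phenyl]-3-[(tert-butyldimethylsilyl)oxy]propan-2-ol, via [2,4-bis(benzyloxy)-6-fluorophenyl]lithium 7 (not isolated)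
Conditions: 2, n-BuLi, THF, −78 °C; then BF3·OEt2 and 6, −78 °C; aq NaHCO3
Reagents that add atoms: none
Why: Directed ortho-lithiation at the most acidic C–H (flanked by fluorine and a benzyloxy group), held at −78 °C so that LiF is not lost, followed by BF3-assisted SN2 opening of the terminal epoxide carbon, which forms C4–C4a and touches neither stereocentre.

Step 6
Reactants: 8 (2S,3R)-1-[2,4-bis(benzyloxy)-6-fluorophenyl]-3-[3,4-bis(benzyloxy)phenyl]-3-[(tert-butyldimethylsilyl)oxy]propan-2-ol
Product: 9 tert-butyl{(1R,2S)-2-(benzyloxy)-3-[2,4-bis(benzyloxy)-6-fluorophenyl]-1-[3,4-bis(benzyloxy)phenyl]propoxy}dimethylsilane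
Conditions: 2-benzyloxy-1-methylpyridinium triflate (2 equiv), MgO, PhCF3, 85 °C
Reagents that add atoms: 2-benzyloxy-1-methylpyridinium triflate C[n+]1ccccc1OCc1ccccc1.[O-]S(=O)(=O)C(F)(F)F
Why: Neutral benzyl transfer from the pyridinium salt avoids forming the C3 alkoxide, which could cause 1,2-silyl migration or five-ring SNAr attack on the C–F bond, and no stereocentre takes part.

Step 7
Reactants: 9 tert-butyl{(1R,2S)-2-(benzyloxy)-3-[2,4-bis(benzyloxy)-6-fluorophenyl]-1-[3,4-bis(benzyloxy)phenyl]propoxy}dimethylsilane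
Product: 10 (1R,2S)-2-(benzyloxy)-3-[2,4-bis(benzyloxy)-6-fluorophenyl]-1-[3,4-bis(benzyloxy)phenyl]propan-1-ol
Conditions: TBAF, AcOH, THF, 0 °C → rt
Reagents that add atoms: none
Why: Fluoride-mediated desilylation, buffered with acetic acid so that no free alkoxide attacks the aryl fluoride prematurely, leaves the benzyl ethers and both stereocentres unchanged.

Step 8
Reactants: 11 (−)-epigallocatechin
Product: 12 5,7,3',4',5'-penta-O-benzyl-(−)-epigallocatechin
Conditions: BnBr (5.5 equiv), K2CO3, DMF, argon, 0 °C → rt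
Reagents that add atoms: benzyl bromide BrCc1ccccc1
Why: Williamson etherification of the five phenols with a carbonate base too weak to deprotonate the C3 alcohol, with air excluded to protect the pyrogallol ring and the mild base chosen to avoid C2 epimerisation.

Step 9
Reactants: 12 5,7,3',4',5'-penta-O-benzyl-(−)-epigallocatechin
Product: 13 3,5,7,3',4',5'-hexa-O-benzyl-(−)-epigallocatechin
Conditions: NaH, BnBr, Bu4NI (cat.), THF/DMF, 0 °C → rt
Reagents that add atoms: benzyl bromide BrCc1ccccc1
Why: Williamson etherification of the remaining secondary alcohol, needed because a free hydroxyl group would quench the organometallic partner in step 11.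

Step 10
Reactants: 13 3,5,7,3',4',5'-hexa-O-benzyl-(−)-epigallocatechin
Product: 14 3,5,7,3',4',5'-hexa-O-benzyl-4β-(2-ethoxyethoxy)-(−)-epigallocatechin (2,3-cis-3,4-trans)
Conditions: DDQ, 2-ethoxyethanol, CH2Cl2, rt
Reagents that add atoms: 2-ethoxyethanol CCOCCO
Why: DDQ benzylic oxidation (hydride abstraction) should occur at C4, the position conjugated with the three ring-A oxygens, and the cation is captured by the alcohol on the β face, anti to the 3-benzyloxy group, to give the 3,4-trans ether.

Step 11
Reactants: 10 (1R,2S)-2-(benzyloxy)-3-[2,4-bis(benzyloxy)-6-fluorophenyl]-1-[3,4-bis(benzyloxy)phenyl]propan-1-ol; 14 3,5,7,3',4',5'-hexa-O-benzyl-4β-(2-ethoxyethoxy)-(−)-epigallocatechin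
Product: 20 undeca-O-benzyl-epigallocatechin-(4β→8)-catechin, via C8-lithiated fluoroarene lithium alkoxide 15 (not isolated), via C8–C8a aryne lithium alkoxide 16 (not isolated), via 8-lithio-penta-O-benzylcatechin 17 (not isolated), via 8-(bromozincio)-penta-O-benzylcatechin 18 (not isolated), via hexa-O-benzyl-epigallocatechin-4-ylium triflate 19 (not isolated)
Conditions: 10, n-BuLi (2.1 equiv), THF (0.02 M), −78 °C; warm to −10 °C; ZnBr2 (1.1 equiv), −10 → 0 °C; dilute with CH2Cl2, −78 °C; 14 (0.9 equiv), TMSOTf (1.5 equiv), −78 → −30 °C; aq NaHCO3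
Reagents that add atoms: none
Why: Proposed new method: n-BuLi forms the C2 lithium alkoxide and then removes H-8 of ring D, the most acidic ring proton because it lies between F-8a and O-7 (15); on warming LiF is lost to give the C8≡C8a aryne 16, the tethered alkoxide adds in the ring plane to C8a (O1–C8a bond, ring F) and the charge appears on C8 as aryllithium 17, which ZnBr2 converts into the milder arylzinc 18 so that TMSOTf can ionise the 4β-(2-ethoxyethoxy) group of 14 to the 2,4,6-trioxygenated benzylic cation 19, and 19 is captured at the carbon–zinc bond by ipso-substitution. The closest known reaction types are the base-induced benzyne ring closure of tethered alcohols to chromans with capture of the resulting ortho-carbanion by an electrophile, the generation of 3-alkoxyarynes from 3-fluoroaryl ethers with alkyllithiums, and the Lewis-acid coupling of C4-ether flavanyl donors with C8–H or C8-boronic acid flavanols; what is new is their combination in one flask on a flavanol precursor. Ring F closes in the 6-exo-dig mode, the attacked in-plane π bond lying outside the new ring. C2 and C3 of the lower unit are not touched because the C2–O bond is never broken, so the anti pattern of 10 becomes the 2,3-trans ring F, and the only new stereocentre, C4 of ring C, is set by attack on the β face of the half-chair cation 19, anti to the α-oriented 3-benzyloxy and 2-aryl groups (3,4-trans). The step needs site-selective metalation, O-addition at C8a only, six- over five-ring closure and C8 over C6 linkage without oligomerisation: the first is secured by fluorine, the second by the three-carbon tether together with the inductive pull of O-7 that polarises the aryne for attack at the distal carbon, the third by the benzyl group on O-3, and the last by the fact that only C8 carries the metal and neither partner has a free hydroxyl group.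

Step 12
Reactants: 20 undeca-O-benzyl-epigallocatechin-(4β→8)-catechin
Product: 21 (−)-epigallocatechin-(4β→8)-(+)-catechin (target)
Conditions: H2 (1 atm), Pd(OH)2/C, THF/MeOH/H2O, rt; filtration and lyophilisation under argon
Reagents that add atoms: none
Why: Catalytic hydrogenolysis should cleave all eleven benzyl ethers in one operation under neutral conditions that leave the acid-sensitive interflavan bond, both C2–O1 bonds and all five stereocentres intact.

Compound list
1 | 1,3,5-trifluorobenzene | Fc1cc(F)cc(F)c1 | starting material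
2 | 1,3-bis(benzyloxy)-5-fluorobenzene | Fc1cc(OCc2ccccc2)cc(OCc2ccccc2)c1 | intermediate
3 | 3,4-bis(benzyloxy)benzaldehyde | O=Cc1ccc(OCc2ccccc2)c(OCc2ccccc2)c1 | starting material
4 | rac-1-[3,4-bis(benzyloxy)phenyl]prop-2-en-1-ol | OC(C=C)c1ccc(OCc2ccccc2)c(OCc2ccccc2)c1 | intermediate
5 | (R)-[3,4-bis(benzyloxy)phenyl][(S)-oxiran-2-yl]methanol | O[C@H](c1ccc(OCc2ccccc2)c(OCc2ccccc2)c1)[C@@H]1CO1 | intermediate
6 | tert-butyl{(R)-[3,4-bis(benzyloxy)phenyl][(S)-oxiran-2-yl]methoxy}dimethylsilane | CC(C)(C)[Si](C)(C)O[C@H](c1ccc(OCc2ccccc2)c(OCc2ccccc2)c1)[C@@H]1CO1 | intermediate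
7 | [2,4-bis(benzyloxy)-6-fluorophenyl]lithium | [Li]c1c(F)cc(OCc2ccccc2)cc1OCc1ccccc1 | intermediate
8 | (2S,3R)-1-[2,4-bis(benzyloxy)-6-fluorophenyl]-3-[3,4-bis(benzyloxy)phenyl]-3-[(tert-butyldimethylsilyl)oxy]propan-2-ol | CC(C)(C)[Si](C)(C)O[C@H](c1ccc(OCc2ccccc2)c(OCc2ccccc2)c1)[C@@H](O)Cc1c(F)cc(OCc2ccccc2)cc1OCc1ccccc1 | intermediate
9 | tert-butyl{(1R,2S)-2-(benzyloxy)-3-[2,4-bis(benzyloxy)-6-fluorophenyl]-1-[3,4-bis(benzyloxy)phenyl]propoxy}dimethylsilane | CC(C)(C)[Si](C)(C)O[C@H](c1ccc(OCc2ccccc2)c(OCc2ccccc2)c1)[C@@H](OCc1ccccc1)Cc1c(F)cc(OCc2ccccc2)cc1OCc1ccccc1 | intermediate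
10 | (1R,2S)-2-(benzyloxy)-3-[2,4-bis(benzyloxy)-6-fluorophenyl]-1-[3,4-bis(benzyloxy)phenyl]propan-1-ol | O[C@H](c1ccc(OCc2ccccc2)c(OCc2ccccc2)c1)[C@@H](OCc1ccccc1)Cc1c(F)cc(OCc2ccccc2)cc1OCc1ccccc1 | intermediate
11 | (−)-epigallocatechin (2R,3R) | Oc1cc(O)c2c(c1)O[C@H](c1cc(O)c(O)c(O)c1)[C@H](O)C2 | starting material
12 | 5,7,3',4',5'-penta-O-benzyl-(−)-epigallocatechin | c1ccccc1COc1cc(OCc3ccccc3)c2c(c1)O[C@H](c1cc(OCc3ccccc3)c(OCc3ccccc3)c(OCc3ccccc3)c1)[C@H](O)C2 | intermediate
13 | 3,5,7,3',4',5'-hexa-O-benzyl-(−)-epigallocatechin | c1ccccc1COc1cc(OCc3ccccc3)c2c(c1)O[C@H](c1cc(OCc3ccccc3)c(OCc3ccccc3)c(OCc3ccccc3)c1)[C@H](OCc3ccccc3)C2 | intermediate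
14 | 3,5,7,3',4',5'-hexa-O-benzyl-4β-(2-ethoxyethoxy)-(−)-epigallocatechin (2,3-cis-3,4-trans) | c1ccccc1COc1cc(OCc3ccccc3)c2c(c1)O[C@H](c1cc(OCc3ccccc3)c(OCc3ccccc3)c(OCc3ccccc3)c1)[C@H](OCc3ccccc3)[C@H]2OCCOCC | intermediate
15 | C8-lithiated fluoroarene lithium alkoxide (O,C8-dilithio derivative of 10) | [Li]O[C@H](c1ccc(OCc2ccccc2)c(OCc2ccccc2)c1)[C@@H](OCc1ccccc1)Cc1c(F)c([Li])c(OCc2ccccc2)cc1OCc1ccccc1 | intermediate
16 | C8–C8a aryne lithium alkoxide | [Li]O[C@H](c1ccc(OCc2ccccc2)c(OCc2ccccc2)c1)[C@@H](OCc1ccccc1)CC1=C(OCc2ccccc2)C=C(OCc2ccccc2)C#C1 | intermediate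
17 | 8-lithio-3,5,7,3',4'-penta-O-benzyl-(+)-catechin | [Li]c1c(OCc3ccccc3)cc(OCc3ccccc3)c2c1O[C@H](c1ccc(OCc3ccccc3)c(OCc3ccccc3)c1)[C@@H](OCc3ccccc3)C2 | intermediate
18 | 8-(bromozincio)-3,5,7,3',4'-penta-O-benzyl-(+)-catechin | Br[Zn]c1c(OCc3ccccc3)cc(OCc3ccccc3)c2c1O[C@H](c1ccc(OCc3ccccc3)c(OCc3ccccc3)c1)[C@@H](OCc3ccccc3)C2 | intermediate
19 | hexa-O-benzyl-epigallocatechin-4-ylium triflate | c1ccccc1COc1cc(OCc3ccccc3)c2c(c1)O[C@H](c1cc(OCc3ccccc3)c(OCc3ccccc3)c(OCc3ccccc3)c1)[C@H](OCc3ccccc3)[CH+]2.[O-]S(=O)(=O)C(F)(F)F | intermediate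
20 | undeca-O-benzyl-epigallocatechin-(4β→8)-catechin | c1ccccc1COc1cc(OCc3ccccc3)c2c(c1)O[C@H](c1cc(OCc3ccccc3)c(OCc3ccccc3)c(OCc3ccccc3)c1)[C@H](OCc3ccccc3)[C@H]2c1c(OCc3ccccc3)cc(OCc3ccccc3)c2c1O[C@H](c1ccc(OCc3ccccc3)c(OCc3ccccc3)c1)[C@@H](OCc3ccccc3)C2 | intermediate
21 | (−)-epigallocatechin-(4β→8)-(+)-catechin | Oc1cc(O)c2c(c1)O[C@H](c1cc(O)c(O)c(O)c1)[C@H](O)[C@H]2c1c(O)cc(O)c2c1O[C@H](c1ccc(O)c(O)c1)[C@@H](O)C2 | target

Total step count: 12
Longest linear sequence: 8 (steps 2, 3, 4, 5, 6, 7, 11, 12)

Steps most likely to fail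

Step 11. Several processes could spoil the step:
- metalation at C6 or at a benzylic CH2, followed by [1,2]-Wittig rearrangement
- addition of the newly formed aryllithium to a second aryne
- proton capture by the C8 carbanion before transmetalation
- attack of the cation at C6 instead of at the metal-bearing carbon

Fallback (from 10, returning at 20): ring F is closed by a plain intramolecular SNAr displacement of fluoride by the potassium alkoxide (KH, THF, 0 → 60 °C). This gives 3,5,7,3',4'-penta-O-benzyl-(+)-catechin F1. F1, used in excess, is then condensed with 14 under TMSOTf catalysis (CH2Cl2, −78 °C) in the established Friedel–Crafts manner. That coupling relies on the innate C8 preference of ring D and on the same β-face attack, and it gives 20.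

Step 5. Lithiation could occur between the two benzyloxy groups instead of next to fluorine. Premature loss of LiF from the aryllithium is possible, as is BF3-induced ionisation of the electron-rich benzylic silyl ether. Fallback (from 2, returning at 8): 2 is brominated with NBS (MeCN, 0 °C) para to one benzyloxy group and ortho to fluorine, giving 1,5-bis(benzyloxy)-2-bromo-3-fluorobenzene F2. Bromine–magnesium exchange with i-PrMgCl·LiCl (THF, −10 °C) gives [2,4-bis(benzyloxy)-6-fluorophenyl]magnesium chloride F3. Opening of 6 under CuI catalysis (THF, −30 → 0 °C), with no boron Lewis acid, then gives 8. In this variant the halogen fixes the position of the metal.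

Step 3. Possible failures are slow epoxidation of the terminal alkene, Lewis-acid ionisation of the electron-rich benzylic alcohol, titanium-promoted opening of the epoxide, and erosion of enantiopurity near half conversion. Fallback (from 4, returning at 5): racemic 4 is resolved by enzymatic acylation (immobilised Candida antarctica lipase B, vinyl acetate, MTBE, 30 °C). This should leave (S)-1-[3,4-bis(benzyloxy)phenyl]prop-2-en-1-ol F4 untouched, while the (R)-enantiomer is converted into (R)-1-[3,4-bis(benzyloxy)phenyl]prop-2-en-1-yl acetate F5. After separation, F4 is epoxidised under hydroxyl direction (VO(acac)2 cat., t-BuOOH, toluene, 0 °C). This reaction favours the erythro product, and chromatographic upgrading of the diastereomeric purity gives 5.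

Further compounds
F1 | step 11 | 3,5,7,3',4'-penta-O-benzyl-(+)-catechin | c1ccccc1COc1cc(OCc3ccccc3)c2c(c1)O[C@H](c1ccc(OCc3ccccc3)c(OCc3ccccc3)c1)[C@@H](OCc3ccccc3)C2
F2 | step 5 | 1,5-bis(benzyloxy)-2-bromo-3-fluorobenzene | Brc1c(F)cc(OCc2ccccc2)cc1OCc1ccccc1
F3 | step 5 | [2,4-bis(benzyloxy)-6-fluorophenyl]magnesium chloride | Cl[Mg]c1c(F)cc(OCc2ccccc2)cc1OCc1ccccc1
F4 | step 3 | (S)-1-[3,4-bis(benzyloxy)phenyl]prop-2-en-1-ol | O[C@H](c1ccc(OCc2ccccc2)c(OCc2ccccc2)c1)C=C
F5 | step 3 | (R)-1-[3,4-bis(benzyloxy)phenyl]prop-2-en-1-yl acetate | CC(=O)O[C@@H](c1ccc(OCc2ccccc2)c(OCc2ccccc2)c1)C=C
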